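**Retrosynthetic overview**
1. Target 27 ⇐ allyl ester 26 (neutral deallylation) ⇐ half-ester 21: Ac2O/NaOAc makes a dienylketene whose 6π-electrocyclization builds the aromatic ring last and acetylates both hydroxyls in the same flask.
2. 21 ⇐ Stobbe condensation of diallyl succinate with the ring B enal 17, which supplies the arene CH, C–CO2R, CH and C–O carbons.
3. 17 ⇐ vinylogous hydroxymethylation of the siloxy diene 16 (sets C1 anti to the C4 side chain) ⇐ enal 15 ⇐ enone 13 by Wittig homologation.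
4. 13 (ring B) ⇐ ring-closing metathesis of allyl ketone 11 ⇐ Weinreb amide 9 ⇐ acid 7.
5. 7 ⇐ Ireland–Claisen rearrangement of ester 4, made from (S)-citronellic acid (carries C11) and (S)-but-3-en-2-ol (its carbinol chirality is transferred to C4). Ring order: ring B first, aromatic ring second.

Assumption: (S)-citronellic acid, (S)-but-3-en-2-ol and diallyl succinate are bought; C1, C4 and C11 in the text mean the target's CH2OAc-bearing ring carbon, the side-chain-bearing ring carbon and the side-chain methine.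

**Route**

Step 1
Reactants: 1 (3S)-3,7-dimethyloct-6-enoic acid; 2 (2S)-but-3-en-2-ol
Product: 4 (2S)-but-3-en-2-yl (3S)-3,7-dimethyloct-6-enoate, via O-acylisourea 3 (not isolated)
Conditions: DCC, DMAP (cat.), CH2Cl2, 0 °C to rt
Reagents that add atoms: none
Why: Steglich esterification acylates the alcohol oxygen without breaking the carbinol C–O bond, so both bought stereocentres are kept.

Step 2
Reactants: 4 (2S)-but-3-en-2-yl (3S)-3,7-dimethyloct-6-enoate
Product: 7 (2S,4E)-2-[(2S)-6-methylhept-5-en-2-yl]hex-4-enoic acid, via silyl ketene acetal 5 (not isolated), via trimethylsilyl ester 6 (not isolated)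
Conditions: LDA, THF, −78 °C; Me3SiCl; −78 °C to rt, then 50 °C; 1 M HCl
Reagents that add atoms: none
Why: Ireland–Claisen [3,3]-sigmatropic rearrangement: the kinetic (E)-silyl ketene acetal reacts through a chair with the carbinol methyl equatorial, so the bought C–O stereocentre is transferred to the new C4 centre (2S) and the alkene is E.

Step 3
Reactants: 7 (2S,4E)-2-[(2S)-6-methylhept-5-en-2-yl]hex-4-enoic acid
Product: 9 (2S,4E)-N-methoxy-N-methyl-2-[(2S)-6-methylhept-5-en-2-yl]hex-4-enamide, via acyl imidazole 8 (not isolated)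
Conditions: CDI, CH2Cl2, rt; then MeNH(OMe)·HCl, rt
Reagents that add atoms: N,O-dimethylhydroxylamine hydrochloride, CNOC.Cl
Why: Weinreb amide formation through the acyl imidazole is near-neutral and does not epimerise the α-centre.

Step 4
Reactants: 9 (2S,4E)-N-methoxy-N-methyl-2-[(2S)-6-methylhept-5-en-2-yl]hex-4-enamide
Product: 11 (5S,7E)-5-[(2S)-6-methylhept-5-en-2-yl]nona-1,7-dien-4-one, via magnesium chelate 10 (not isolated)
Conditions: CH2=CHCH2MgBr, THF, −78 to 0 °C; cold aq. NH4Cl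
Reagents that add atoms: allylmagnesium bromide, C=CC[Mg]Br
Why: Weinreb ketone synthesis: the chelated tetrahedral adduct stops over-addition, and the cold neutral quench keeps the β,γ-alkene and the α-centre in place.

Step 5
Reactants: 11 (5S,7E)-5-[(2S)-6-methylhept-5-en-2-yl]nona-1,7-dien-4-one
Product: 13 (6S)-6-[(2S)-6-methylhept-5-en-2-yl]cyclohex-2-en-1-one, via cyclohex-3-enone 12 (not isolated)
Conditions: (H2IMes)(PCy3)Cl2Ru=CHPh (second-generation Grubbs catalyst, 3 mol%), CH2Cl2, 40 °C; then DBU (10 mol%), 0 °C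
Reagents that add atoms: none
Why: Ring-closing metathesis of the allyl and (E)-propenyl groups closes ring B with loss of propene (the trisubstituted side-chain alkene is much slower), then base moves the alkene into conjugation through the extended dienolate.

Step 6
Reactants: 13 (6S)-6-[(2S)-6-methylhept-5-en-2-yl]cyclohex-2-en-1-one
Product: 15 (6S)-6-[(2S)-6-methylhept-5-en-2-yl]cyclohex-1-ene-1-carbaldehyde, via methyl dienol ether 14 (not isolated)
Conditions: Ph3P(CH2OMe)Cl, KN(SiMe3)2, THF, −78 to 0 °C; then 2 M HCl, THF, rt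
Reagents that add atoms: (methoxymethyl)triphenylphosphonium chloride, COC[P+](c1ccccc1)(c1ccccc1)c1ccccc1.[Cl-]; water, O
Why: Wittig methoxymethylenation gives a 1-methoxy diene, and acid hydrolysis with protonation at the diene terminus gives the conjugated enal, with the ring alkene now next to C4.

Step 7
Reactants: 15 (6S)-6-[(2S)-6-methylhept-5-en-2-yl]cyclohex-1-ene-1-carbaldehyde
Product: 16 tert-butyl(dimethyl)silyl dienol ether of 15
Conditions: tBuMe2SiOTf, Et3N, CH2Cl2, 0 °C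
Reagents that add atoms: tert-butyldimethylsilyl trifluoromethanesulfonate, CC(C)(C)[Si](C)(C)OS(=O)(=O)C(F)(F)F
Why: O-silylation followed by γ-deprotonation gives the linear 1-siloxy diene; the C4 hydrogen is not on the conjugated path and is untouched.

Step 8
Reactants: 16 tert-butyl(dimethyl)silyl dienol ether of 15
Product: 17 (3R,6S)-3-(hydroxymethyl)-6-[(2S)-6-methylhept-5-en-2-yl]cyclohex-1-ene-1-carbaldehyde
Conditions: aq. HCHO (37%), Yb(OTf)3 (10 mol%), THF, rt
Reagents that add atoms: formaldehyde, C=O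
Why: Vinylogous Mukaiyama aldol (lanthanide-triflate hydroxymethylation) at the γ-carbon: allylic 1,3-strain with the siloxymethylidene holds the C4 side chain pseudoaxial, so formaldehyde adds to the opposite face and the new C1 centre is trans to it.

Step 9
Reactants: 17 (3R,6S)-3-(hydroxymethyl)-6-[(2S)-6-methylhept-5-en-2-yl]cyclohex-1-ene-1-carbaldehyde; 18 diallyl butanedioate
Product: 21 (3E)-4-[(3R,6S)-3-(hydroxymethyl)-6-[(2S)-6-methylhept-5-en-2-yl]cyclohex-1-en-1-yl]-3-[(prop-2-en-1-yloxy)carbonyl]but-3-enoic acid, via aldol adduct 19 (not isolated), via paraconate lactone 20 (not isolated)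
Conditions: KOtBu (2.5 equiv), tBuOH–THF, 0 °C to rt; 1 M HCl
Reagents that add atoms: none
Why: Stobbe condensation (aldol, lactonisation, E1cB ring opening) gives the (E)-alkylidene succinate with the free acid on the CH2 arm and the ring cis to it, as the cyclisation needs.

Step 10
Reactants: 21 (3E)-4-[(3R,6S)-3-(hydroxymethyl)-6-[(2S)-6-methylhept-5-en-2-yl]cyclohex-1-en-1-yl]-3-[(prop-2-en-1-yloxy)carbonyl]but-3-enoic acid
Product: 26 prop-2-en-1-yl (5R,8S)-4-(acetyloxy)-5-[(acetyloxy)methyl]-8-[(2S)-6-methylhept-5-en-2-yl]-5,6,7,8-tetrahydronaphthalene-2-carboxylate, via mixed anhydride 22 (not isolated), via dienylketene 23 (not isolated), via cyclohexadienone 24 (not isolated), via phenol 25 (not isolated)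
Conditions: Ac2O, NaOAc, 140 °C
Reagents that add atoms: acetic anhydride, CC(=O)OC(C)=O
Why: Acetate eliminates the mixed anhydride to a dienylketene, whose thermal 6π-electrocyclization forms the aromatic ring; tautomerisation gives the phenol, which is acetylated together with the primary alcohol, and neither ring B stereocentre is touched.

Step 11
Reactants: 26 prop-2-en-1-yl (5R,8S)-4-(acetyloxy)-5-[(acetyloxy)methyl]-8-[(2S)-6-methylhept-5-en-2-yl]-5,6,7,8-tetrahydronaphthalene-2-carboxylate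
Product: 27 (5R,8S)-4-(acetyloxy)-5-[(acetyloxy)methyl]-8-[(2S)-6-methylhept-5-en-2-yl]-5,6,7,8-tetrahydronaphthalene-2-carboxylic acid
Conditions: Pd(PPh3)4 (5 mol%), PhNHMe, THF, rt
Reagents that add atoms: none
Why: Tsuji–Trost allyl transfer from the ester to N-methylaniline with zerovalent palladium frees the acid under neutral conditions that leave both acetates and the alkene alone.

**Compound list**
1 | (3S)-3,7-dimethyloct-6-enoic acid [(S)-citronellic acid] | C[C@H](CC(=O)O)CCC=C(C)C | starting material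
2 | (2S)-but-3-en-2-ol | C[C@H](O)C=C | starting material
3 | O-acylisourea from 1 and DCC | C[C@H](CC(=O)OC(=NC1CCCCC1)NC1CCCCC1)CCC=C(C)C | intermediate
4 | (2S)-but-3-en-2-yl (3S)-3,7-dimethyloct-6-enoate | C[C@H](CC(=O)O[C@@H](C)C=C)CCC=C(C)C | intermediate
5 | {[(1E,3S)-1-{[(2S)-but-3-en-2-yl]oxy}-3,7-dimethylocta-1,6-dien-1-yl]oxy}trimethylsilane | C[C@H](/C=C(/O[Si](C)(C)C)O[C@@H](C)C=C)CCC=C(C)C | intermediate
6 | trimethylsilyl (2S,4E)-2-[(2S)-6-methylhept-5-en-2-yl]hex-4-enoate | C/C=C/C[C@@H]([C@@H](C)CCC=C(C)C)C(=O)O[Si](C)(C)C | intermediate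
7 | (2S,4E)-2-[(2S)-6-methylhept-5-en-2-yl]hex-4-enoic acid | C/C=C/C[C@@H]([C@@H](C)CCC=C(C)C)C(=O)O | intermediate
8 | (2S,4E)-1-(imidazol-1-yl)-2-[(2S)-6-methylhept-5-en-2-yl]hex-4-en-1-one | C/C=C/C[C@@H]([C@@H](C)CCC=C(C)C)C(=O)n1ccnc1 | intermediate
9 | (2S,4E)-N-methoxy-N-methyl-2-[(2S)-6-methylhept-5-en-2-yl]hex-4-enamide | C/C=C/C[C@@H]([C@@H](C)CCC=C(C)C)C(=O)N(C)OC | intermediate
10 | bromomagnesium alkoxide of the allyl adduct of 9 (chelated hemiaminal) | C/C=C/C[C@@H]([C@@H](C)CCC=C(C)C)C(O[Mg]Br)(CC=C)N(C)OC | intermediate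
11 | (5S,7E)-5-[(2S)-6-methylhept-5-en-2-yl]nona-1,7-dien-4-one | C/C=C/C[C@@H]([C@@H](C)CCC=C(C)C)C(=O)CC=C | intermediate
12 | (6S)-6-[(2S)-6-methylhept-5-en-2-yl]cyclohex-3-en-1-one | O=C1CC=CC[C@H]1[C@@H](C)CCC=C(C)C | intermediate
13 | (6S)-6-[(2S)-6-methylhept-5-en-2-yl]cyclohex-2-en-1-one | O=C1C=CCC[C@H]1[C@@H](C)CCC=C(C)C | intermediate
14 | (4S)-3-(methoxymethylidene)-4-[(2S)-6-methylhept-5-en-2-yl]cyclohex-1-ene (E/Z mixture) | COC=C1C=CCC[C@H]1[C@@H](C)CCC=C(C)C | intermediate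
15 | (6S)-6-[(2S)-6-methylhept-5-en-2-yl]cyclohex-1-ene-1-carbaldehyde | O=CC1=CCCC[C@H]1[C@@H](C)CCC=C(C)C | intermediate
16 | tert-butyl(dimethyl){[(6S)-6-[(2S)-6-methylhept-5-en-2-yl]cyclohex-2-en-1-ylidene]methoxy}silane (siloxy group drawn syn to C6) | CC(C)(C)[Si](C)(C)O/C=C1/C=CCC[C@H]1[C@@H](C)CCC=C(C)C | intermediate
17 | (3R,6S)-3-(hydroxymethyl)-6-[(2S)-6-methylhept-5-en-2-yl]cyclohex-1-ene-1-carbaldehyde | O=CC1=C[C@H](CO)CC[C@H]1[C@@H](C)CCC=C(C)C | intermediate
18 | diallyl butanedioate (diallyl succinate) | C=CCOC(=O)CCC(=O)OCC=C | starting material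
19 | diallyl 2-{hydroxy[(3R,6S)-3-(hydroxymethyl)-6-[(2S)-6-methylhept-5-en-2-yl]cyclohex-1-en-1-yl]methyl}butanedioate (new centres unassigned) | C=CCOC(=O)CC(C(=O)OCC=C)C(O)C1=C[C@H](CO)CC[C@H]1[C@@H](C)CCC=C(C)C | intermediate
20 | prop-2-en-1-yl 2-[(3R,6S)-3-(hydroxymethyl)-6-[(2S)-6-methylhept-5-en-2-yl]cyclohex-1-en-1-yl]-5-oxooxolane-3-carboxylate (new centres unassigned) | O=C1CC(C(=O)OCC=C)C(O1)C2=C[C@H](CO)CC[C@H]2[C@@H](C)CCC=C(C)C | intermediate
21 | (3E)-4-[(3R,6S)-3-(hydroxymethyl)-6-[(2S)-6-methylhept-5-en-2-yl]cyclohex-1-en-1-yl]-3-[(prop-2-en-1-yloxy)carbonyl]but-3-enoic acid | OC(=O)C/C(=C\C1=C[C@H](CO)CC[C@H]1[C@@H](C)CCC=C(C)C)C(=O)OCC=C | intermediate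
22 | mixed acetic anhydride of 21 with the primary alcohol acetylated | CC(=O)OC(=O)C/C(=C\C1=C[C@H](COC(C)=O)CC[C@H]1[C@@H](C)CCC=C(C)C)C(=O)OCC=C | intermediate
23 | prop-2-en-1-yl (2E)-2-{[(3R,6S)-3-[(acetyloxy)methyl]-6-[(2S)-6-methylhept-5-en-2-yl]cyclohex-1-en-1-yl]methylidene}-4-oxobut-3-enoate (dienylketene) | O=C=C/C(=C\C1=C[C@H](COC(C)=O)CC[C@H]1[C@@H](C)CCC=C(C)C)C(=O)OCC=C | intermediate
24 | prop-2-en-1-yl (5R,8S)-5-[(acetyloxy)methyl]-8-[(2S)-6-methylhept-5-en-2-yl]-4-oxo-4,4a,5,6,7,8-hexahydronaphthalene-2-carboxylate (4a centre unassigned) | O=C1C=C(C(=O)OCC=C)C=C2[C@H]([C@@H](C)CCC=C(C)C)CC[C@@H](COC(C)=O)C12 | intermediate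
25 | prop-2-en-1-yl (5R,8S)-5-[(acetyloxy)methyl]-4-hydroxy-8-[(2S)-6-methylhept-5-en-2-yl]-5,6,7,8-tetrahydronaphthalene-2-carboxylate | CC(=O)OC[C@@H]1CC[C@@H]([C@@H](C)CCC=C(C)C)c2cc(C(=O)OCC=C)cc(O)c21 | intermediate
26 | prop-2-en-1-yl (5R,8S)-4-(acetyloxy)-5-[(acetyloxy)methyl]-8-[(2S)-6-methylhept-5-en-2-yl]-5,6,7,8-tetrahydronaphthalene-2-carboxylate | CC(=O)OC[C@@H]1CC[C@@H]([C@@H](C)CCC=C(C)C)c2cc(C(=O)OCC=C)cc(OC(C)=O)c21 | intermediate
27 | (5R,8S)-4-(acetyloxy)-5-[(acetyloxy)methyl]-8-[(2S)-6-methylhept-5-en-2-yl]-5,6,7,8-tetrahydronaphthalene-2-carboxylic acid | CC(=O)OC[C@@H]1CC[C@@H]([C@@H](C)CCC=C(C)C)c2cc(C(=O)O)cc(OC(C)=O)c21 | target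

**Step count**
Total steps: 11. Longest linear sequence: 11 steps (1 → 27).

**Three steps most likely to fail, with fallbacks**

Step 6. The basic ylide may enolise the hindered ketone of 13, giving low conversion or epimerising the centre next to the carbonyl. The fallback sets out from 13 and comes back at 15. Dimethylsulfonium methylide (Me3S+ I−, KN(SiMe3)2, THF, −10 °C) adds to the carbonyl to give the vinyl oxirane (4S)-4-[(2S)-6-methylhept-5-en-2-yl]-1-oxaspiro[2.5]oct-7-ene F1. MgBr2·OEt2 then opens the oxirane at the allylic carbon with hydride shift (Meinwald rearrangement) to the β,γ-unsaturated aldehyde (6S)-6-[(2S)-6-methylhept-5-en-2-yl]cyclohex-2-ene-1-carbaldehyde F2, and a trace of DBU moves the alkene into conjugation to give 15.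

Step 8. This step sets C1, and both the γ-regioselectivity and the facial selectivity rest on a conformational argument, not on direct precedent for this substrate. The fallback sets out from 13 and comes back at 17, replacing steps 6 to 8. (Methoxymethoxy)methyllithium (Bu3SnCH2OCH2OMe, n-BuLi, THF, −78 °C) adds to the ketone anti to the neighbouring side chain, and Ac2O traps the alkoxide as (1S,6S)-1-[(methoxymethoxy)methyl]-6-[(2S)-6-methylhept-5-en-2-yl]cyclohex-2-en-1-yl acetate F3. The cuprate (MeOCH2OCH2)2CuLi (same lithium reagent with CuI) displaces the acetate SN2′ and anti, which places the new CH2O group trans to the side chain and gives (3R,6S)-1,3-bis[(methoxymethoxy)methyl]-6-[(2S)-6-methylhept-5-en-2-yl]cyclohex-1-ene F4. Dilute HCl in MeOH at 0 °C frees [(3R,6S)-3-(hydroxymethyl)-6-[(2S)-6-methylhept-5-en-2-yl]cyclohex-1-en-1-yl]methanol F5, and MnO2 oxidises only the allylic alcohol to give 17.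

Step 9. KOtBu can deprotonate the enal at its γ-position (epimerising C1) and the free alkoxide can transesterify the succinate. The fallback sets out from 17 and comes back at 21. The phosphonate 1-allyl 4-tert-butyl 2-(diethoxyphosphoryl)butanedioate F6 is made from allyl (diethoxyphosphoryl)acetate, NaH and tert-butyl bromoacetate. A Horner–Wadsworth–Emmons reaction with 17 under LiCl/DBU in MeCN gives 1-allyl 4-tert-butyl (2E)-2-{[(3R,6S)-3-(hydroxymethyl)-6-[(2S)-6-methylhept-5-en-2-yl]cyclohex-1-en-1-yl]methylidene}butanedioate F7. Me3SiOTf/2,6-lutidine followed by aqueous work-up removes the tert-butyl group to give 21.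

**Further compounds**
F1 | step 6 | (4S)-4-[(2S)-6-methylhept-5-en-2-yl]-1-oxaspiro[2.5]oct-7-ene (spiro centre mixed) | C1OC12C=CCC[C@H]2[C@@H](C)CCC=C(C)C
F2 | step 6 | (6S)-6-[(2S)-6-methylhept-5-en-2-yl]cyclohex-2-ene-1-carbaldehyde (C1 epimers) | O=CC1C=CCC[C@H]1[C@@H](C)CCC=C(C)C
F3 | step 8 | (1S,6S)-1-[(methoxymethoxy)methyl]-6-[(2S)-6-methylhept-5-en-2-yl]cyclohex-2-en-1-yl acetate | CC(=O)O[C@@]1(COCOC)C=CCC[C@H]1[C@@H](C)CCC=C(C)C
F4 | step 8 | (3R,6S)-1,3-bis[(methoxymethoxy)methyl]-6-[(2S)-6-methylhept-5-en-2-yl]cyclohex-1-ene | COCOCC1=C[C@H](COCOC)CC[C@H]1[C@@H](C)CCC=C(C)C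
F5 | step 8 | [(3R,6S)-3-(hydroxymethyl)-6-[(2S)-6-methylhept-5-en-2-yl]cyclohex-1-en-1-yl]methanol | OCC1=C[C@H](CO)CC[C@H]1[C@@H](C)CCC=C(C)C
F6 | step 9 | 1-allyl 4-tert-butyl 2-(diethoxyphosphoryl)butanedioate | CCOP(=O)(OCC)C(CC(=O)OC(C)(C)C)C(=O)OCC=C
F7 | step 9 | 1-allyl 4-tert-butyl (2E)-2-{[(3R,6S)-3-(hydroxymethyl)-6-[(2S)-6-methylhept-5-en-2-yl]cyclohex-1-en-1-yl]methylidene}butanedioate | CC(C)(C)OC(=O)C/C(=C\C1=C[C@H](CO)CC[C@H]1[C@@H](C)CCC=C(C)C)C(=O)OCC=C
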